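Chains were the product I had to hand over. The length of a chain is monomer in chains divided by chains begun, and the earlier runs show the first of these but not the second.

| setting | Tuesday's | Monday's | red | teal |
|---|---|---|---|---|
| free monomer | 6.2 mM | 33 mM | 43 mM | 10 mM |
| transfer agent | 1.29 mM | 1.29 mM | 1.29 mM | 1.29 mM |
| initiator | 0.46 mol% | 0.46 mol% | 0.46 mol% | 0.46 mol% |
| remark | run made earlier | run made earlier |  |  |
| time |  |  | 10 min | 10 min |

| run | time / min | monomer in chains / % | free monomer / % |
|---|---|---|---|
| Tuesday's | 0.250 | 1.0 | 100.1 |
| Tuesday's | 0.833 | 0 | 99.6 |
| Tuesday's | 1.33 | 0.8 | 99.2 |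
| Tuesday's | 2.00 | 3.1 | 97.4 |
| Tuesday's | 3.00 | 4.9 | 95.6 |
| Tuesday's | 4.00 | 7.7 | 93.0 |
| Tuesday's | 5.00 | 10.3 | 89.1 |
| Monday's | 0.250 | 0.4 | 99.7 |
| Monday's | 0.833 | 9.4 | 89.0 |
| Monday's | 1.33 | 18.9 | 83.2 |
| Monday's | 2.00 | 28.8 | 70.2 |
| Monday's | 3.00 | 41.8 | 62.1 |
| Monday's | 4.00 | 49.5 | 47.0 |
| Monday's | 5.00 | 59.7 | 40.0 |

(readings scatter by 1 percentage point)

* which of the two ends with the longer chains by the average number of monomer units in a chain (chains begun, living or dead) ("neither" if they lie within 10 %) (red / teal / neither)
* average number of monomer units in a chain (chains begun, living or dead) at the end, red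
* average number of monomer units in a chain (chains begun, living or dead) at the end, teal

- the average divides the monomer in chains by the number of chains begun, living and dead together
- the numbers in the tables scatter with a standard deviation of 1 percentage point
- the earlier runs do not show the number of chains; that part of a forecast is a guess

I left this note for whoever took the bench next. In Monday's run free monomer fell to 40.0 % at 5.00 min, which reads as a time constant τ (the time to fall by a factor e) of 5.46 min. Tuesday's fell to 89.1 % at 5.00 min, so its τ read 43.3 min. Tuesday's τ read longer than Monday's by a factor 7.93, with the free monomer and initiator charges both smaller by a factor 5.32 and the same 1.29 mM of transfer agent. As my own guess, I took the growing ends to follow the initiator, with one chain begun per initiator and none begun by the transfer agent.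

That gives the full length F, the monomer units per initiator charged (the target degree of polymerisation), which is the inverse of the loading: 217 in red and teal alike. The length is then F times the fraction of monomer in chains.

Scaling Monday's τ inversely with the charge gave red 4.19 min, so at 10 min about 90.8 % in chains and a length of 197. Teal, scaled from Tuesday's and from Monday's, came out at 31.1 % and 42.6 %, a length of 67.5 and 92.4. Do not stop either flask early, since on this reckoning length grows with the monomer in chains.

The forecast said red, with 28 and 4, guessing chains begun at “about 1.3 mM if the transfer agent is efficient, plus initiator-derived chains”. The flasks gave red, with 200 for red and 86.8 for teal.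

    free monomer + living end → monomer in chains + living end, rate k1*[living end]*[free monomer] (k = 24.0 L mol⁻¹ s⁻¹)
    living end + transfer agent → dead chain (kL = 0.540 L mol⁻¹ s⁻¹)
    free monomer + initiator → living end + monomer in chains (k = 1.30 L mol⁻¹ s⁻¹)
    initiator → spent initiator (k = 0.00160 s⁻¹)

A neighbouring flask was teal with the transfer agent raised to 3.2 mM. At 10.0 min it held 29.0 % of its monomer in chains, so F gives 62.9, and the flask gave 71.1. Its chains begun, living ends and dead chains together, came to 0.0408 mM, against 0.0408 mM in teal, from an initiator charge of 0.0460 mM, of which 0.00519 mM stood as spent initiator.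

The runs were computed with made-up constants, noise included.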